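## The problem

Compound 29 is a flavone (rings A, C and B) whose ring B 2'-oxygen is tied back to C3 through a –CH[C(CH3)2OH]–CH2– bridge, so a seven-membered oxepine (ring D) is fused to both the pyranone and ring B. The bridge carbon next to oxygen is the only stereocentre (R). Nothing else in the molecule can direct it, so it must come from a reagent-controlled step; as an ether carbon it cannot epimerise, and the only later danger is ionisation at it or at the neighbouring tertiary carbinol. Ring A is substituted everywhere except C8, with 5-OH, the (E)-3-methylbut-1-enyl chain at C6 and 7-OMe in a row. Classical flavone chemistry would have to place a carbon chain between two oxygens of a phloroglucinol and then tell 5-OH, 7-OMe and 4'-OH apart. The styrene-type alkene beside the chelated 5-OH rules out hydrogenolysis and strong acid, the tertiary alcohol dehydrates under the same acids, and the 4-pyranone is opened by amines and hot alkoxide, so the endgame must be mild. The enabling feature is the C5–C8 edge of ring A: hydroxyl at C5, carbon substituent at C6, alkoxy at C7 and hydrogen at C8 is the pattern left by a ketene plus ynol ether benzannulation. C5 comes from the ketene carbonyl, C6–C7 from the alkyne, C8 from a diazo carbon, and C4a=C8a from the alkene of a pyranone that is already in place. The task therefore reduces to diazo ketone 16 (rings B, C, D) and methoxy enyne 23.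

## Retrosynthesis

**29 ⇒ 28.** The two methoxymethyl ethers (4'-O and tertiary O) are cut last. They survive base, diazo chemistry, light and 80 °C, and they come off with a silyl triflate and a pyridine base without free protic acid. Benzyl ethers would need hydrogen, which the C6 alkene forbids. The 5-OH needs no protection because the key step delivers it free and chelated.

**28 ⇒ 16 + 23.** Four bonds of ring A are cut: C8–C8a, C5–C6, C7–C8 and C4a–C5. The neighbouring cut, closing ring C onto a finished ring A (Baker–Venkataraman type), would need a pentasubstituted acetophenone with the chain already between two oxygens. Here the reagents write the pattern: the alkyne brings OMe and chain, the ketene oxygen becomes 5-OH. Precursor 16 has no ring A at all and 23 is an eight-carbon fragment. The forward reaction must add the ynol ether to the ketene in one orientation, close only onto C4a, and be driven by light that the diazo group absorbs but the aryl pyranone does not.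

**23 ⇒ 19 + 22; 22 ⇒ 21 ⇒ 20; 19 ⇒ 17.** The enyne is cut at its sp–sp2 bond. Alkenyl iodide 19 comes from alkyne 17 through alkenylzirconium 18, which fixes the E geometry. The methoxyethynyl unit comes from chloroacetal 20 through lithium acetylide 21 and zinc acetylide 22. A methoxy ynol ether is chosen over an ethoxy one because it cannot fragment by a retro-ene path when the key step is heated.

**16 ⇒ 14 ⇒ 13 ⇒ 12.** The diazoacetyl group is traced through mixed anhydride 15 to acid 14, and 14 to methyl ester 13 and diol 12. Both hydroxyls of 12 are capped in one operation, after ring D is closed and after the only acid-catalysed step of the sequence.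

**12 ⇒ 11 ⇒ 10.** Ring D is opened at its O–CH bond: the 2'-phenoxide of 11 attacks the secondary epoxide carbon (7-exo, SN2, inversion). Making this bond at a benzoxepinone stage, before the pyranone exists, was set aside. There a phenoxide and an epoxide would sit beside an enolisable ketone or β-diketone, whose enolate can open the epoxide itself (3-exo at carbon, 5-exo at oxygen). In 11 no enolisable position is left. Diphenol 11 arises from bis(allyl) ether 10; allyl is the one phenol protection that survives the earlier base and acid steps and leaves under conditions the epoxide tolerates.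

**10 ⇒ 9.** The stereocentre is traced to a Shi epoxidation of the prenyl alkene of 9 (catalyst enantiomer specified in step 5). Only this alkene is trisubstituted and electron-rich.

**9 ⇒ 8 ⇒ 6 + 7.** The pyranone is cut at O1–C8a (cyclodehydration of triketo ester 8) and at C4a–C8a (Claisen acylation of the terminal methyl of diketone 6 by dimethyl oxalate 7). The prenyl group has to be in place first, because C3 of a finished pyranone cannot be alkylated selectively.

**6 ⇒ 4 + 5; 4 ⇒ 2 + 3; 2 ⇒ 1.** The C3–CH2 bond is cut to β-diketone 4 and prenyl bromide 5. The C3–C4 bond is cut to acetophenone 2 and ethyl acetate 3. Ether 2 comes from 2,4-dihydroxyacetophenone 1. All of 1, 3, 5, 7, 17 and 20 are catalogue compounds.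

## Roads not taken

**Alternative 1:** The cut is at C2–C1' and C3–CH2 of a complete ring A/C chromone A1. In the forward sense CuBr·SMe2 (monovalent copper) would mediate conjugate addition of aryl Grignard reagent A2 to C2 of A1, and the enolate would be alkylated at C3 by bromo ketone A3 to give flavanone A4. Dehydrogenation to the flavone, enantioselective reduction of the side-chain ketone, SNAr closure of ring D onto the 2'-fluoride and deprotection would follow.
- Merits: three components meet in one flask, no photochemistry is needed, and both halves are complete before union. In convergence this road is better than the chosen one.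
- Weak points: A1 already contains the whole ring A problem (chain between two oxygens, selective 7-O-methylation). 5-Alkoxychromones are reluctant acceptors. The flavanone enolate can expel the ring oxygen and open to a chalcone faster than a hindered α-bromo ketone alkylates it. The stereocentre would come late, from reagent-controlled reduction of a ketone flanked by a quaternary carbon, and the re-oxidation to the flavone must spare the styrene.
- Comparison: against the better convergence, the chosen plan sets a ring A built in one step with its regiochemistry built in, and a stereocentre set early and transferred by SN2.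

**Alternative 2:** The cut is at C1'–C2 and C2–C3, with C2 supplied as carbon monoxide. Bromo ketone A5 would be treated with Pd(dba)2 (zerovalent palladium), Xantphos, CO and base. The acylpalladium species would be captured by the ketone enolate to give cyclic 1,3-diketone A6, and acid would then close ring C through the free C8a hydroxyl.
- Merits: one carbon from a gas, ring D and the diketone formed together, and an endgame shorter than the chosen one (A6 is a dehydration and a deprotection from 29).
- Weak points: the same enolate can arylate directly without CO insertion and give a six-membered chromane. O-acylation gives an enol lactone. The free phenol and the tertiary alcohol are competing traps for the acylpalladium, and the styrene is exposed to palladium. A5 again requires the fully substituted ring A ketone.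
- Comparison: against the shorter endgame, the chosen plan sets a key step whose selectivity rests on alkyne polarity rather than on a rate competition, and a ring A that need not be made beforehand.

**Alternative 3:** The cut is at O1–C8a, C4–C4a and O1–C2. CsF would release the ring A aryne from silyl triflate A7. The carboxylate of chloro acid A8 would add to it, the acyl group would shift from oxygen to the aryl anion, and the new phenoxide would displace the vinylic chloride to give A9, the tris(methoxymethyl) ether of 29.
- Merits: the most convergent of the four plans, with ring C forged from two finished halves at room temperature. The 5-alkoxy group steers the carboxylate to C8a, which is the sense required. A9 is one step from 29, as 28 is.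
- Weak points: A7 is a benzene with five different substituents, and making it costs more steps than all of ring A in the chosen route. The acyl shift competes with protonation of the aryl anion to a plain aryl ester. A8 has to be made through an enolisable benzoxepinone, the stage at which ring D closure is exposed to enolate side reactions.
- Comparison: against the superior convergence, the chosen plan sets a much cheaper ring A and a ring D closure free of enolate competition.

Key step: step 12

Remark on locants: flavone numbering is used for all pyranone intermediates (O1; C2 bonded to ring B; C3; C4 carbonyl; C4a; C8a bearing the carboxyl-derived group; ring B primed). In the monocyclic esters 9–11 pyran C2/C3/C5/C6 correspond to C8a/C4a/C3/C2.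

Assumption: the L-fructose-derived enantiomer of the Shi ketone is available (purchased or made from L-sorbose), and diazomethane is used as a freshly prepared ether solution.

## Route

Step 1
Reactants: 1 2,4-dihydroxyacetophenone
Product: 2 2,4-bis(allyloxy)acetophenone
Conditions: allyl bromide (2.6 equiv.), K2CO3 (3 equiv.), DMF, 60 °C
Reagents that add atoms: allyl bromide, C=CCBr
Why: Williamson ether synthesis; the chelated 2-OH needs DMF and warming but should alkylate with excess bromide. Allyl is chosen because both ethers can later be removed together under palladium catalysis without harming an epoxide, an ester or the pyranone.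

Step 2
Reactants: 2 2,4-bis(allyloxy)acetophenone; 3 ethyl acetate
Product: 4 1-[2,4-bis(allyloxy)phenyl]butane-1,3-dione
Conditions: NaH (3 equiv.), 3 (5 equiv.), THF, 0 °C to reflux; aq. HCl work-up
Reagents that add atoms: none
Why: Crossed Claisen condensation of an aryl methyl ketone with ethyl acetate, driven by deprotonation of the β-diketone formed. The allyl ethers are inert to hydride base.

Step 3
Reactants: 4 1-[2,4-bis(allyloxy)phenyl]butane-1,3-dione; 5 1-bromo-3-methylbut-2-ene
Product: 6 1-[2,4-bis(allyloxy)phenyl]-2-(3-methylbut-2-en-1-yl)butane-1,3-dione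
Conditions: 5 (1.05 equiv.), K2CO3 (1.5 equiv.), acetone, 25 to 50 °C
Reagents that add atoms: none
Why: C-alkylation of a β-diketone enolate by a soft allylic bromide; one equivalent of bromide and a carbonate base should hold back dialkylation. The new sp3 centre is enolisable and becomes sp2 in the next step, so its configuration is irrelevant.

Step 4
Reactants: 6 1-[2,4-bis(allyloxy)phenyl]-2-(3-methylbut-2-en-1-yl)butane-1,3-dione; 7 dimethyl oxalate
Product: 9 methyl 6-[2,4-bis(allyloxy)phenyl]-5-(3-methylbut-2-en-1-yl)-4-oxo-4H-pyran-2-carboxylate, via triketo ester 8 (not isolated)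
Conditions: LiN(i-Pr)2 (3.2 equiv.), THF, −78 to −20 °C; 7 (1.3 equiv.), −78 to 0 °C; AcOH; then TsOH·H2O (0.1 equiv.), toluene, 60 °C
Reagents that add atoms: none
Why: The β-diketone dianion is acylated at its terminal carbon by the oxalate (Claisen condensation), the third equivalent of amide taking up the more acidic triketo ester as it forms. Acid-catalysed cyclodehydration of the 2,4,6-triketo ester is the classical entry to 4-oxo-4H-pyran-2-carboxylates. Catalytic sulfonic acid in toluene at 60 °C should leave the prenyl alkene and the allyl ethers alone.

Step 5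
Reactants: 9 methyl 6-[2,4-bis(allyloxy)phenyl]-5-(3-methylbut-2-en-1-yl)-4-oxo-4H-pyran-2-carboxylate
Product: 10 methyl 6-[2,4-bis(allyloxy)phenyl]-5-{[(2S)-3,3-dimethyloxiran-2-yl]methyl}-4-oxo-4H-pyran-2-carboxylate
Conditions: 1,2:4,5-di-O-isopropylidene-β-L-erythro-2,3-hexodiulo-2,6-pyranose (0.3 equiv.), KHSO5 (as 2KHSO5·KHSO4·K2SO4, 1.5 equiv.), K2CO3, n-Bu4NHSO4 (cat.), MeCN–CH2(OMe)2, aq. Na2B4O7–Na2EDTA buffer (pH 10.5), 0 °C
Reagents that add atoms: potassium peroxymonosulfate, [K+].[O-]S(=O)(=O)OO
Why: Shi epoxidation; the electrophilic dioxirane should attack only the trisubstituted prenyl alkene, since the allyl ethers are monosubstituted and the pyranone alkenes electron-poor. The D-fructose ketone gives (R)-epoxides from R–CH2–CH=C(CH3)2 alkenes through the spiro transition state, so its mirror image used here should give the (S)-epoxide. This carbon becomes the ring D stereocentre.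

Step 6
Reactants: 10 methyl 6-[2,4-bis(allyloxy)phenyl]-5-{[(2S)-3,3-dimethyloxiran-2-yl]methyl}-4-oxo-4H-pyran-2-carboxylate
Product: 12 methyl ester of the rings B/C/D pyranone acid with free 4'-OH and free tertiary OH (R), via diphenol epoxide 11 (not isolated)
Conditions: Pd(PPh3)4 (5 mol%), K2CO3 (4 equiv.), MeOH, 25 °C then 50 °C
Reagents that add atoms: none
Why: Palladium-catalysed deallylation (π-allyl capture by methoxide, degenerate with the methyl ester) frees both phenoxides. The 2'-phenoxide should then open the epoxide at its secondary carbon in a 7-exo-tet SN2 closure with inversion, turning the (S)-epoxide into the (R)-ether. No enolisable carbonyl is present to compete, and the 4'-phenoxide cannot reach the epoxide.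

Step 7
Reactants: 12 methyl ester of the rings B/C/D pyranone acid with free 4'-OH and free tertiary OH (R)
Product: 13 rings B/C/D pyranone methyl ester bis(methoxymethyl) ether (R)
Conditions: MOMCl (6 equiv.), i-Pr2NEt (8 equiv.), n-Bu4NI (0.2 equiv.), CH2Cl2, 0 to 40 °C
Reagents that add atoms: chloromethyl methyl ether, COCCl
Why: Acetal-type O-alkylation; the phenol reacts quickly, and the tertiary alcohol should follow with iodide catalysis and warming. Both caps are needed so that diazomethane cannot methylate the phenol and no hydroxyl can intercept a ketene.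

Step 8
Reactants: 13 rings B/C/D pyranone methyl ester bis(methoxymethyl) ether (R)
Product: 14 rings B/C/D pyranone-8a-carboxylic acid bis(methoxymethyl) ether (R)
Conditions: LiOH·H2O (1.3 equiv.), THF–H2O, 0 °C; then cold 0.5 M HCl to pH 3–4
Reagents that add atoms: lithium hydroxide, [Li+].[OH-]
Why: Saponification of an ester activated by the electron-poor pyranone, so a small excess of hydroxide at 0 °C should suffice and leave the ring closed. The acetals are stable to base and to a brief cold acidification.

Step 9
Reactants: 14 rings B/C/D pyranone-8a-carboxylic acid bis(methoxymethyl) ether (R)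
Product: 16 rings B/C/D pyranone diazomethyl ketone bis(methoxymethyl) ether (R), via mixed carbonic anhydride 15 (not isolated)
Conditions: i-BuOCOCl (1.1 equiv.), N-methylmorpholine (1.1 equiv.), THF, −15 °C; CH2N2 (3 equiv., Et2O), −15 to 0 °C, dark; AcOH quench
Reagents that add atoms: diazomethane, C=[N+]=[N-]; isobutyl chloroformate, CC(C)COC(Cl)=O (its atoms stay only in 15)
Why: Mixed-anhydride activation and C-acylation of diazomethane (the first stage of an Arndt–Eistert sequence) under neutral conditions that spare the acetals. Acylation at −15 to 0 °C should outrun dipolar cycloaddition to the pyranone alkene.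

Step 10
Reactants: 17 3-methylbut-1-yne
Product: 19 (E)-1-iodo-3-methylbut-1-ene, via alkenylzirconocene chloride 18 (not isolated)
Conditions: Cp2Zr(H)Cl (1.1 equiv.), CH2Cl2, 0 to 25 °C; I2 (1.05 equiv.), 0 °C
Reagents that add atoms: iodine, II; Cp2Zr(H)Cl, [H][Zr](Cl)(C1C=CC=C1)C1C=CC=C1 (zirconium stays only in 18)
Why: Hydrozirconation is syn and puts the metal on the terminal carbon; iodinolysis proceeds with retention and should give the E alkenyl iodide only.

Step 11
Reactants: 20 2-chloro-1,1-dimethoxyethane; 19 (E)-1-iodo-3-methylbut-1-ene
Product: 23 (E)-1-methoxy-5-methylhex-3-en-1-yne, via lithium methoxyacetylide 21 (not isolated), via methoxyethynylzinc chloride 22 (not isolated)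
Conditions: 20 (1.5 equiv.), LiNEt2 (from Et2NH and n-BuLi, 4.5 equiv.), THF, −78 to 0 °C; ZnCl2 (1.6 equiv.), 0 °C; 19, Pd(PPh3)4 (3 mol%), THF, 25 °C
Reagents that add atoms: lithium diethylamide, CCN([Li])CC (lithium stays only in 21); zinc dichloride, Cl[Zn]Cl (zinc stays only in 22)
Why: Two eliminations (methanol, then HCl) and deprotonation convert the chloroacetal into lithium methoxyacetylide. Transmetalation to zinc and Negishi coupling should join it to the alkenyl iodide with retention of the E geometry.

Step 12
Reactants: 16 rings B/C/D pyranone diazomethyl ketone bis(methoxymethyl) ether (R); 23 (E)-1-methoxy-5-methylhex-3-en-1-yne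
Product: 28 bis(methoxymethyl) ether of the target with free 5-OH (R), via pyranonylketene 24 (not isolated), via cyclobutenone 25 (not isolated), via dienylketene 26 (not isolated), via cyclohexadienone 27 (not isolated)
Conditions: 23 (2.5 equiv.), ClCH2CH2Cl (0.1 M, degassed), hν (390–410 nm LEDs), 20 °C; then 80 °C
Reagents that add atoms: none
Why: Violet light should excite only the diazo ketone of 16, which loses N2 with a 1,2-shift of pyranone C8a to the diazo carbon (photochemical Wolff rearrangement) to give ketene 24. Ynol ether 23 adds across the ketene C=C in a polar (2+2) step: its alkenyl-bearing, nucleophilic carbon bonds to the ketene carbonyl carbon and its methoxy-bearing carbon to the ketene CH, giving cyclobutenone 25 and fixing the chain at C6 and OMe at C7. At 80 °C 25 opens by 4π electrocyclic cleavage of its C(=O)–CH bond to dienylketene 26, whose ketene carbon closes onto pyranone C4a in a thermally allowed 6π electrocyclization that forms six-membered ring A as dienone 27; enolisation of C4a–H then gives the chelated 5-OH phenol 28. This is the diazo ketone form of the Danheiser benzannulation, known for cycloalkenyl, aryl and heteroaryl diazomethyl ketones with alkoxy- and siloxyalkynes; here the pyranone C4a=C8a bond takes the place of the alkene or arene bond. No stereocentre is created (the sp3 carbons of 25 and 27 are transient), and the ring D centre is remote and untouched. The step needs regioselectivity in the (2+2) addition, secured by the polarisation of the ynol ether, and site selectivity in the closure, secured because C4a is the only carbon flanking C8a; the E alkene of 23 lies outside every pericyclic array and should be retained. The methoxy ynol ether cannot fragment by a retro-ene path at 80 °C, and the new 5-OH is hydrogen-bonded to C4=O and hindered, which should limit its acylation by leftover ketene.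

Step 13
Reactants: 28 bis(methoxymethyl) ether of the target with free 5-OH (R)
Product: 29 target (R): 5,4'-dihydroxy-7-methoxy-6-[(E)-3-methylbut-1-enyl]flavone with the 2'-O–CH[C(CH3)2OH]–CH2–C3 bridge
Conditions: Me3SiOTf (5 equiv.), 2,2'-bipyridyl (7.5 equiv.), CH2Cl2, 0 to 25 °C; then H2O
Reagents that add atoms: none
Why: Silyl triflate with 2,2'-bipyridyl converts methoxymethyl ethers into silyl ethers or bipyridinium acetals that water hydrolyses; cleavage occurs at the acetal carbon, so the stereocentre is not touched. No free strong acid is present, so the styrene beside 5-OH, the tertiary alcohol and the 7-OMe group should survive.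

## Compound list

1 | 2,4-dihydroxyacetophenone | CC(=O)c1ccc(O)cc1O | starting material
2 | 1-[2,4-bis(prop-2-en-1-yloxy)phenyl]ethan-1-one | CC(=O)c1ccc(OCC=C)cc1OCC=C | intermediate
3 | ethyl acetate | CCOC(C)=O | starting material
4 | 1-[2,4-bis(prop-2-en-1-yloxy)phenyl]butane-1,3-dione | CC(=O)CC(=O)c1ccc(OCC=C)cc1OCC=C | intermediate
5 | 1-bromo-3-methylbut-2-ene (prenyl bromide) | CC(C)=CCBr | starting material
6 | 1-[2,4-bis(prop-2-en-1-yloxy)phenyl]-2-(3-methylbut-2-en-1-yl)butane-1,3-dione (racemic, enolisable C2) | CC(=O)C(CC=C(C)C)C(=O)c1ccc(OCC=C)cc1OCC=C | intermediate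
7 | dimethyl oxalate | COC(=O)C(=O)OC | starting material
8 | methyl 6-[2,4-bis(prop-2-en-1-yloxy)phenyl]-5-(3-methylbut-2-en-1-yl)-2,4,6-trioxohexanoate (not isolated) | COC(=O)C(=O)CC(=O)C(CC=C(C)C)C(=O)c1ccc(OCC=C)cc1OCC=C | intermediate
9 | methyl 6-[2,4-bis(prop-2-en-1-yloxy)phenyl]-5-(3-methylbut-2-en-1-yl)-4-oxo-4H-pyran-2-carboxylate | COC(=O)c1cc(=O)c(CC=C(C)C)c(o1)-c1ccc(OCC=C)cc1OCC=C | intermediate
10 | methyl 6-[2,4-bis(prop-2-en-1-yloxy)phenyl]-5-{[(2S)-3,3-dimethyloxiran-2-yl]methyl}-4-oxo-4H-pyran-2-carboxylate | COC(=O)c1cc(=O)c(C[C@@H]2OC2(C)C)c(o1)-c1ccc(OCC=C)cc1OCC=C | intermediate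
11 | methyl 6-(2,4-dihydroxyphenyl)-5-{[(2S)-3,3-dimethyloxiran-2-yl]methyl}-4-oxo-4H-pyran-2-carboxylate (not isolated) | COC(=O)c1cc(=O)c(C[C@@H]2OC2(C)C)c(o1)-c1ccc(O)cc1O | intermediate
12 | rings B/C/D diol ester: 4-pyranone with CO2CH3 at C8a and H at C4a, C2 bonded to C1' of ring B, oxepine bridge C3–CH2–CH[C(CH3)2OH]–O–C2' with (R) carbon, 4'-OH | COC(=O)c1cc(=O)c2c(o1)-c1ccc(O)cc1O[C@@H](C(C)(C)O)C2 | intermediate
13 | bis(methoxymethyl) ether of 12 (4'-OCH2OCH3 and C(CH3)2OCH2OCH3; R) | COC(=O)c1cc(=O)c2c(o1)-c1ccc(OCOC)cc1O[C@@H](C(C)(C)OCOC)C2 | intermediate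
14 | carboxylic acid corresponding to 13 (CO2H at C8a; R) | OC(=O)c1cc(=O)c2c(o1)-c1ccc(OCOC)cc1O[C@@H](C(C)(C)OCOC)C2 | intermediate
15 | mixed anhydride of 14 with isobutyl carbonic acid (R; not isolated) | CC(C)COC(=O)OC(=O)c1cc(=O)c2c(o1)-c1ccc(OCOC)cc1O[C@@H](C(C)(C)OCOC)C2 | intermediate
16 | diazomethyl ketone of 14 (C8a–CO–CH=N2; R) | [N-]=[N+]=CC(=O)c1cc(=O)c2c(o1)-c1ccc(OCOC)cc1O[C@@H](C(C)(C)OCOC)C2 | intermediate
17 | 3-methylbut-1-yne | CC(C)C#C | starting material
18 | chlorobis(cyclopentadienyl)[(E)-3-methylbut-1-enyl]zirconium (not isolated) | CC(C)/C=C/[Zr](Cl)(C1C=CC=C1)C1C=CC=C1 | intermediate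
19 | (E)-1-iodo-3-methylbut-1-ene | CC(C)/C=C/I | intermediate
20 | 2-chloro-1,1-dimethoxyethane (chloroacetaldehyde dimethyl acetal) | COC(CCl)OC | starting material
21 | lithium methoxyacetylide (not isolated) | COC#C[Li] | intermediate
22 | methoxyethynylzinc chloride (not isolated) | COC#C[Zn]Cl | intermediate
23 | (E)-1-methoxy-5-methylhex-3-en-1-yne | COC#C/C=C/C(C)C | intermediate
24 | ketene from 16: C8a–CH=C=O on the rings B/C/D pyranone (R; not isolated) | O=C=Cc1cc(=O)c2c(o1)-c1ccc(OCOC)cc1O[C@@H](C(C)(C)OCOC)C2 | intermediate
25 | 3-methoxy-2-[(E)-3-methylbut-1-enyl]-4-(pyranon-8a-yl)cyclobut-2-en-1-one (ring D centre R, C4 of the four-membered ring unassigned; not isolated) | COC1=C(/C=C/C(C)C)C(=O)C1c1cc(=O)c2c(o1)-c1ccc(OCOC)cc1O[C@@H](C(C)(C)OCOC)C2 | intermediate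
26 | dienylketene O=C=C(alkenyl)–C(OCH3)=CH–(pyranon-8a-yl), ketene and pyranone cis on the enol ether bond (R; not isolated) | COC(=C/c1cc(=O)c2c(o1)-c1ccc(OCOC)cc1O[C@@H](C(C)(C)OCOC)C2)/C(=C=O)/C=C/C(C)C | intermediate
27 | cyclohexa-2,4-dienone tautomer of 28 with sp3 C4a–H (ring D centre R, C4a unassigned; not isolated) | COC1=C(/C=C/C(C)C)C(=O)C2C(=O)C3=C(OC2=C1)c1ccc(OCOC)cc1O[C@@H](C(C)(C)OCOC)C3 | intermediate
28 | 4'-O,tertiary-O-bis(methoxymethyl) ether of the target, 5-OH free (R) | COc1cc2oc3c(c(=O)c2c(O)c1/C=C/C(C)C)C[C@H](C(C)(C)OCOC)Oc1cc(OCOC)ccc1-3 | intermediate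
29 | target: 5,4'-dihydroxy-7-methoxy-6-[(E)-3-methylbut-1-enyl]flavone bridged from 2'-O to C3 by –CH[C(CH3)2OH]–CH2– (R) | COc1cc2oc3c(c(=O)c2c(O)c1/C=C/C(C)C)C[C@H](C(C)(C)O)Oc1cc(O)ccc1-3 | target

## Step count and least certain steps

Total: 13 steps. Longest linear sequence: 11 steps (steps 1–9, 12, 13); steps 10 and 11 make the enyne.

**Step 12 (key step).** The likeliest failure is competing absorption of light by the aryl pyranone chromophore and by the flavone product as it builds up. The Wolff rearrangement would then stall or the pyranone would enter its own photochemistry, while the ketene is lost by dimerisation before the conjugated ynol ether adds. The fallback generates the same ketene in the dark, sets out from 16 and returns at 28. Silver-catalysed Wolff rearrangement of 16 in wet THF (PhCO2Ag, Et3N) would give the homologous pyranon-8a-ylacetic acid F1. 1-Chloro-N,N,2-trimethylprop-1-en-1-amine would convert it under neutral conditions into the acid chloride F2. Dehydrochlorination of F2 with Et3N in toluene in the presence of 23 would give ketene 24, and warming to 80 °C would carry the sequence through 25, 26 and 27 to 28.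

**Step 4.** The likeliest failure is loss of material during dianion acylation: attack of the excess amide on the oxalate, O-acylation, or retro-Claisen loss of the acetyl group. Acid-induced addition of an enol to the prenyl alkene before the pyranone closes is a second risk. The fallback replaces the dianion by a neutral silyl dienol ether, sets out from 6 and returns at 8 and so at 9. Two-stage silylation of 6 (Me3SiCl, Et3N; then LiN(i-Pr)2, Me3SiCl) would give the 1,3-bis(trimethylsilyloxy)diene F3. Its terminal carbon would be acylated by methyl chlorooxalate at −78 °C; aqueous work-up gives 8, which is closed to 9 as before.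

**Step 6.** The likeliest failure is attack of methoxide or adventitious hydroxide on the activated ester and the pyranone while the allyl groups leave. A slow 7-exo closure by a phenoxide conjugated to the pyranone would also let intermolecular epoxide opening compete. The fallback changes the temporary phenol protection so that the phenoxide is released by fluoride in an aprotic medium; it sets out from 9 and returns at 12. Deallylation of 9 before any epoxide is present (Pd(PPh3)4, K2CO3, MeOH) would give the prenyl diphenol F4. Silylation (i-Pr3SiCl, imidazole, DMF) would give the bis(triisopropylsilyl) ether F5. Shi epoxidation as in step 5 would give the (S)-epoxide F6. n-Bu4NF in THF would then remove both silyl groups and the 2'-phenoxide would close ring D to 12.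

**Step 9.** The likeliest failure is 1,3-dipolar cycloaddition of diazomethane to the electron-poor C4a=C8a alkene, or attack at the carbonate carbonyl of the mixed anhydride. The fallback avoids diazomethane, sets out from 14 and returns at 16. Coupling of 14 with N,O-dimethylhydroxylamine (EDC·HCl, N-methylmorpholine) would give the Weinreb amide F7, and MeMgBr at −78 °C would give the 8a-acetyl pyranone F8. Trifluoroacetylation of its enolate (LiN(SiMe3)2, CF3CO2CH2CF3) would give the trifluoromethyl diketone F9. Diazo transfer with loss of the trifluoroacetyl group (MsN3, Et3N, H2O, MeCN) would then give 16.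

**Step 11.** The likeliest failure is decomposition of the lithium or zinc methoxyacetylide before coupling, hydration of the ynol ether on work-up, and loss of the volatile product. The fallback builds the triple bond by elimination rather than by coupling, sets out from 19 and returns at 23. Iodine–lithium exchange on 19 (t-BuLi, −78 °C) and acylation with N-methoxy-N-methyl-2-methoxyacetamide would give (E)-1-methoxy-5-methylhex-3-en-2-one F10. Enolisation toward the methoxymethylene group and triflation (LiN(SiMe3)2, PhNTf2) would give the enol triflate F11, and KOt-Bu would eliminate triflate to give 23.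

## Further compounds

F1 | step 12 | pyranon-8a-ylacetic acid of the rings B/C/D series, bis(methoxymethyl) ether (R) | OC(=O)Cc1cc(=O)c2c(o1)-c1ccc(OCOC)cc1O[C@@H](C(C)(C)OCOC)C2
F2 | step 12 | acid chloride of F1 (R) | ClC(=O)Cc1cc(=O)c2c(o1)-c1ccc(OCOC)cc1O[C@@H](C(C)(C)OCOC)C2
F3 | step 4 | 1,3-bis(trimethylsilyloxy)diene of 6 | C=C(O[Si](C)(C)C)C(CC=C(C)C)=C(O[Si](C)(C)C)c1ccc(OCC=C)cc1OCC=C
F4 | step 6 | methyl 6-(2,4-dihydroxyphenyl)-5-(3-methylbut-2-en-1-yl)-4-oxo-4H-pyran-2-carboxylate | COC(=O)c1cc(=O)c(CC=C(C)C)c(o1)-c1ccc(O)cc1O
F5 | step 6 | bis(triisopropylsilyl) ether of F4 | COC(=O)c1cc(=O)c(CC=C(C)C)c(o1)-c1ccc(O[Si](C(C)C)(C(C)C)C(C)C)cc1O[Si](C(C)C)(C(C)C)C(C)C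
F6 | step 6 | (S)-epoxide of F5 | COC(=O)c1cc(=O)c(C[C@@H]2OC2(C)C)c(o1)-c1ccc(O[Si](C(C)C)(C(C)C)C(C)C)cc1O[Si](C(C)C)(C(C)C)C(C)C
F7 | step 9 | N-methoxy-N-methylamide of 14 (R) | CON(C)C(=O)c1cc(=O)c2c(o1)-c1ccc(OCOC)cc1O[C@@H](C(C)(C)OCOC)C2
F8 | step 9 | 8a-acetyl pyranone of the rings B/C/D series, bis(methoxymethyl) ether (R) | CC(=O)c1cc(=O)c2c(o1)-c1ccc(OCOC)cc1O[C@@H](C(C)(C)OCOC)C2
F9 | step 9 | 4,4,4-trifluoro-1-(pyranon-8a-yl)butane-1,3-dione derived from F8 (R) | O=C(CC(=O)C(F)(F)F)c1cc(=O)c2c(o1)-c1ccc(OCOC)cc1O[C@@H](C(C)(C)OCOC)C2
F10 | step 11 | (E)-1-methoxy-5-methylhex-3-en-2-one | COCC(=O)/C=C/C(C)C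
F11 | step 11 | (3E)-1-methoxy-5-methylhexa-1,3-dien-2-yl trifluoromethanesulfonate | COC=C(OS(=O)(=O)C(F)(F)F)/C=C/C(C)C
A1 | alternative 1 | 7-methoxy-5-(methoxymethoxy)-6-[(E)-3-methylbut-1-enyl]chromen-4-one | COc1cc2occc(=O)c2c(OCOC)c1/C=C/C(C)C
A2 | alternative 1 | [2-fluoro-4-(methoxymethoxy)phenyl]magnesium bromide | COCOc1ccc([Mg]Br)c(F)c1
A3 | alternative 1 | 1-bromo-3-methyl-3-(triethylsilyloxy)butan-2-one | CC[Si](CC)(CC)OC(C)(C)C(=O)CBr
A4 | alternative 1 | 2-aryl-3-(2-oxoalkyl)flavanone, C2 and C3 unassigned | COc1cc2OC(c3ccc(OCOC)cc3F)C(CC(=O)C(C)(C)O[Si](CC)(CC)CC)C(=O)c2c(OCOC)c1/C=C/C(C)C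
A5 | alternative 2 | ring A aryl ketone carrying the (R)-configured 2-bromo-5-(methoxymethoxy)phenyl ether side chain | COc1cc(O)c(C(=O)CC[C@H](C(C)(C)O)Oc2cc(OCOC)ccc2Br)c(OCOC)c1/C=C/C(C)C
A6 | alternative 2 | benzoxepine-fused 1,3-diketone with free C8a hydroxyl (R) | COc1cc(O)c(C(=O)C2C[C@H](C(C)(C)O)Oc3cc(OCOC)ccc3C2=O)c(OCOC)c1/C=C/C(C)C
A7 | alternative 3 | 5-methoxy-3-(methoxymethoxy)-4-[(E)-3-methylbut-1-enyl]-2-(trimethylsilyl)phenyl trifluoromethanesulfonate | COc1cc(OS(=O)(=O)C(F)(F)F)c([Si](C)(C)C)c(OCOC)c1/C=C/C(C)C
A8 | alternative 3 | (R)-5-chloro-8-(methoxymethoxy)-2-[2-(methoxymethoxy)propan-2-yl]-2,3-dihydro-1-benzoxepine-4-carboxylic acid | OC(=O)C1=C(Cl)c2ccc(OCOC)cc2O[C@@H](C(C)(C)OCOC)C1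
A9 | alternative 3 | tris(methoxymethyl) ether of the target (R) | COc1cc2oc3c(c(=O)c2c(OCOC)c1/C=C/C(C)C)C[C@H](C(C)(C)OCOC)Oc1cc(OCOC)ccc1-3
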